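Target was lost slowly in the midnight run, so I wanted that slowness as a number before I trusted any peak.

| flask | starting material | second substrate | free catalyst | remark | time |
|---|---|---|---|---|---|
| midnight | 0.34 M | 1 M | 5 mM | run made earlier |  |
| summer | 0.75 M | 1 M | 5 mM | run made earlier |  |
| flask | 0.50 M | 1.00 M | 5.0 mM |  | 2.5 d |

| run | time / h | target / % | starting material / % |
|---|---|---|---|
| midnight | 3.00 | 46.1 | 51.6 |
| midnight | 5.00 | 65.8 | 32.0 |
| midnight | 8.00 | 80.9 | 14.0 |
| midnight | 15.0 | 86.0 | 2.2 |
| midnight | 25.0 | 77.3 | 0.6 |
| midnight | 40.0 | 68.8 | 0.1 |
| summer | 3.00 | 35.5 | 63.9 |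
| summer | 5.00 | 52.9 | 44.8 |
| summer | 8.00 | 73.0 | 23.7 |
| summer | 15.0 | 85.9 | 3.0 |
| summer | 25.0 | 79.8 | 0 |
| summer | 40.0 | 69.2 | 0 |

(standard deviation of a reading: 0.5 percentage points)

- the numbers in the tables scatter with a standard deviation of 0.5 percentage points

- the moment within 2.5 d at which there is most target
- the amount of target, in percent of the starting material charged, at that time

I worked with what was left, and added the two columns of the midnight table. The sum stood at 88.2% at 15.0 h and at 77.9% at 25.0 h, so I read from it a loss constant of 0.0124 h⁻¹. In the midnight run, starting material went from 14.0% at 8.00 h to 2.2% at 15.0 h. I took that fall as pseudo-first-order, with a making constant of 0.264 h⁻¹, though the lower reading carries its scatter.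

My carried number is the loss ratio 0.0470, the loss constant over the making constant, a selectivity factor. For two first-order steps in a row, the peak fraction is the ratio raised to the power ratio over one minus ratio, and at the peak the starting material left is the ratio times the target. For the flask, with c(starting material) at 0.50 M, I assumed the same ratio. So I expected a peak of 86.0% with 4.04% left. I carried the midnight and summer readings at 8.00 h forward to that remainder with the making constant. That gave estimates of 0.529 d for the midnight run and 0.612 d for the summer run, and I expected the flask between them.

The forecast named a single time, 0.58 d, and 86.3%: “The maximum falls where formation equals loss”.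

The flask gave 85.8% at 0.561 d.

    starting material + free catalyst ⇌ catalyst intermediate A (K = 450 L mol⁻¹, k = 86.0 L mol⁻¹ h⁻¹)
    catalyst intermediate A → free catalyst + target (k = 33.0 h⁻¹)
    second substrate + free catalyst ⇌ catalyst intermediate B (K = 0.330 L mol⁻¹, k = 60.0 L mol⁻¹ h⁻¹)
    catalyst intermediate B → free catalyst + second product (k = 3.10 h⁻¹)
    target ⇌ isomer of the product (K = 0.980, k = 0.0140 h⁻¹)

At that moment the flask held 85.8% target and 10.9% isomer of the product. The ratio times that target gives 4.03% starting material, and the flask held 3.28%. A neighbour flask was charged with 2.00 mM free catalyst, everything else as before. I kept the loss constant and scaled the making constant with the catalyst charge, so the ratio became 0.117 and the peak 75.3%. That neighbour flask reached 75.3%.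

(The numbers in the tables stem from a simulated flask from invented constants; the scatter is artificial.)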